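**Retrosynthetic overview**
- The strategy rests on the contiguous triad C6(O)-C7(C11 branch)-C8(O), flanked by the vinyl carbon C5 and by C9. These five carbons and O8 are laid onto a γ-butyrolactone scaffold (C5 carbonyl, C6 α, C7 β, C8 γ, C9 side arm) that is not a ring of the target.
- Key disconnection: C7-C11 and C6-O are made together on an (S)-5-(silyloxymethyl)butenolide by vinylcuprate addition and enolate hydroxylation. C8 relays its configuration to C7, and C7 relays it to C6.
- Scaffold opening: the lactol and an α-bromo ylide give the Z C4=C5 alkene, with C15 as the ester and Br on C4 as the handle for C3/C2 (Sonogashira). This frees O8.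
- The C9 aldehyde takes on C10 (chelate control). Directed epoxidation and hydride opening give C10 and C14. The C1 aldehyde and the C2 iodoalkyne then close C1-C2.
- Ring order: ten-membered carbocycle (C1-C2), then furanone (O10-C3, 5-endo-dig), then α-methylene-γ-lactone (O6-C12) in the last step. Both esters go on before the lactone, so that O8 cannot compete for C12.

Key step: step 3

Remark: locants C1-C15 are the germacrane locants of the target (On is the oxygen on Cn); the lactol and the macrocyclic C1 carbinol are carried as epimer mixtures because C5 and C1 become sp2 centres.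

**Route**

Step 1
Reactants: 1 (S)-5-(hydroxymethyl)furan-2(5H)-one; 2 tert-butyl(chloro)diphenylsilane
Product: 3 (S)-5-[(tert-butyldiphenylsilyloxy)methyl]furan-2(5H)-one
Conditions: imidazole, DMF, 0 °C to rt
Reagents that add atoms: tert-butyl(chloro)diphenylsilane 2, CC(C)(C)[Si](Cl)(c1ccccc1)c1ccccc1
Why: Imidazole-promoted O-silylation of the primary alcohol should be clean, leaves C8 untouched and installs the bulky arm that later shields one face of the butenolide.

Step 2
Reactants: 4 2-bromoprop-2-en-1-ol; 5 4-methoxybenzyl chloride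
Product: 6 2-bromo-3-(4-methoxybenzyloxy)prop-1-ene
Conditions: NaH, Bu4NI (cat.), THF, 0 °C to rt
Reagents that add atoms: 4-methoxybenzyl chloride 5, COc1ccc(CCl)cc1
Why: Williamson etherification of the sodium alkoxide with the benzylic chloride under iodide catalysis should proceed without touching the vinyl bromide.

Step 3
Reactants: 3 (S)-5-[(tert-butyldiphenylsilyloxy)methyl]furan-2(5H)-one; 6 2-bromo-3-(4-methoxybenzyloxy)prop-1-ene; 7 2-(phenylsulfonyl)-3-phenyloxaziridine
Product: 11 (3S,4S,5S)-5-[(tert-butyldiphenylsilyloxy)methyl]-3-hydroxy-4-[3-(4-methoxybenzyloxy)prop-1-en-2-yl]oxolan-2-one (all-trans), via vinyllithium 8 (not isolated), via divinylcuprate 9 (not isolated), via lithium enolate 10 (not isolated)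
Conditions: 6 (2.2 equiv), t-BuLi (4.4 equiv), Et2O, -78 °C; CuBr·SMe2 (1.1 equiv), -78 to -40 °C; 3, Et2O/THF, -78 °C; 7 (2.5 equiv), THF, -78 °C; aq. NH4Cl
Reagents that add atoms: 2-bromo-3-(4-methoxybenzyloxy)prop-1-ene 6, C=C(Br)COCc1ccc(OC)cc1; 2-(phenylsulfonyl)-3-phenyloxaziridine 7, O=S(=O)(c1ccccc1)N1OC1c1ccccc1
Why: Bromine-lithium exchange and transmetalation give the Gilman-type divinylcuprate 9, which binds the butenolide alkene, adds at the β-carbon C7 and forms C7-C11 by reductive elimination (organocuprate conjugate addition), leaving lithium enolate 10. The enolate carbon C6 then displaces nitrogen at the oxaziridine oxygen and the hemiaminal collapses to the sulfonimine (Davis enolate hydroxylation), so that C7-C11 and C6-O arise in one flask in the manner of known tandem conjugate addition/enolate trapping sequences. No ring is closed, because the five-membered lactone C5-C6-C7-C8-O8 serves only as a scaffold. C7 is controlled by C8, since the silyloxymethyl arm blocks its own face and the cuprate enters anti to it, and C6 is controlled by the new C7 branch, since the oxaziridine meets the planar enolate anti to that branch, which should give the all-trans 6,7,8-array. The step needs 1,4- over 1,2-addition, secured by the soft cuprate, and oxidation faster than proton transfer or addition of the enolate to the sulfonimine, secured by the low temperature, the hindered β-branched enolate and an excess of 7 that also consumes the residual vinylcopper.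

Step 4
Reactants: 11 all-trans hydroxy lactone
Product: 12 O6-TBS ether of 11 (all-trans lactone)
Conditions: TBSOTf, 2,6-lutidine, CH2Cl2, 0 °C
Reagents that add atoms: tert-butyldimethylsilyl triflate, CC(C)(C)[Si](C)(C)OS(=O)(=O)C(F)(F)F
Why: Silyl triflate/lutidine O-silylation caps the hindered C6 hydroxyl under conditions too mild to enolise the lactone, so C6 is kept, and a secondary TBS ether is chosen because it outlasts the primary TBDPS ether in step 9.

Step 5
Reactants: 12 O6-TBS lactone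
Product: 13 lactol of 12 (oxolan-2-ol, C5 epimers; C6, C7, C8 as in 11)
Conditions: i-Bu2AlH (1.2 equiv), CH2Cl2, -78 °C; aq. potassium sodium tartrate
Reagents that add atoms: none
Why: Partial reduction of the γ-lactone with i-Bu2AlH stops at the aluminium hemiacetal at -78 °C and should give the lactol, whose C5 epimers are of no consequence because C5 becomes sp2.

Step 6
Reactants: 14 ethyl (triphenylphosphoranylidene)acetate
Product: 15 ethyl bromo(triphenylphosphoranylidene)acetate
Conditions: NBS, CH2Cl2, -20 °C to rt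
Reagents that add atoms: N-bromosuccinimide, O=C1CCC(=O)N1Br
Why: Electrophilic bromination of the stabilised ylide at carbon and loss of the proton to the succinimide anion should regenerate a stabilised α-bromo ylide.

Step 7
Reactants: 13 lactol; 15 ethyl bromo(triphenylphosphoranylidene)acetate
Product: 16 ethyl (Z)-2-bromohept-2-enoate carrying 4-OTBS (C6), 5-[3-(PMB-oxy)prop-1-en-2-yl] (C7), 6-OH (C8) and 7-OTBDPS (C9)
Conditions: 15 (2 equiv), PhCO2H (cat.), toluene, 80 °C
Reagents that add atoms: ethyl bromo(triphenylphosphoranylidene)acetate 15, CCOC(=O)C(Br)=P(c1ccccc1)(c1ccccc1)c1ccccc1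
Why: Wittig olefination of the hydroxy aldehyde tautomer of the lactol with a stabilised α-bromo ylide puts the ester (C15) trans to C6, which defines the C4=C5 geometry (Z-bromoalkene, Br at the future C3 site cis to C6), opens the scaffold ring and frees O8-H.

Step 8
Reactants: 16 bromoenoate alcohol
Product: 17 O8-MOM ether of 16
Conditions: MOMCl, i-Pr2NEt, Bu4NI (cat.), CH2Cl2, 0 to 40 °C
Reagents that add atoms: chloromethyl methyl ether, COCCl
Why: Alkylation of O8-H with MOMCl under a hindered amine base, too weak to start oxa-Michael addition to C5, should give the acetal ether that serves as the chelating group in step 13.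

Step 9
Reactants: 17 MOM ether
Product: 18 C9 primary alcohol (O6-TBS, O8-MOM, O12-PMB and the bromoenoate retained)
Conditions: Bu4NF/AcOH (1:1), THF, 0 °C to rt
Reagents that add atoms: none
Why: Buffered fluoride desilylation attacks the unhindered primary TBDPS ether faster than the hindered secondary TBS ether, and the acetic acid keeps the freed alkoxide from silyl migration or conjugate addition.

Step 10
Reactants: 18 C9 alcohol; 19 ethynyltrimethylsilane
Product: 20 ethyl (E)-2-[(trimethylsilyl)ethynyl]hept-2-enoate analogue of 18 (C3 cis to C6, C15 ester trans to C6)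
Conditions: 19, PdCl2(PPh3)2 (5 mol %), CuI (10 mol %), Et3N, THF, rt
Reagents that add atoms: ethynyltrimethylsilane 19, C#C[Si](C)(C)C
Why: Sonogashira coupling: zerovalent palladium inserts into the activated C4-Br bond and the copper acetylide is transferred with retention of the alkene geometry, so that C3 ends cis to C6.

Step 11
Reactants: 20 enynoate alcohol
Product: 21 C9 aldehyde
Conditions: DMP, CH2Cl2, 0 °C to rt
Reagents that add atoms: none
Why: Dess-Martin oxidation works under near-neutral conditions and should give the α-alkoxy aldehyde without epimerisation at C8.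

Step 12
Reactants: 4 2-bromoprop-2-en-1-ol
Product: 22 (2-bromoallyloxy)triethylsilane
Conditions: Et3SiCl, imidazole, CH2Cl2, 0 °C
Reagents that add atoms: chlorotriethylsilane, CC[Si](Cl)(CC)CC
Why: Imidazole-promoted silylation gives the acid-labile TES ether that can later be removed in the presence of TBS and TBDPS ethers.

Step 13
Reactants: 21 C9 aldehyde; 22 (2-bromoallyloxy)triethylsilane
Product: 25 C9 allylic alcohol with the 3-(triethylsilyloxy)prop-1-en-2-yl group as C10, C14 and C1 (O8 and O9 syn), via vinyllithium 23 (not isolated), via vinylmagnesium bromide 24 (not isolated)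
Conditions: 22 (3 equiv), t-BuLi (6 equiv), Et2O, -78 °C; MgBr2·OEt2 (3.3 equiv); added to 21 and MgBr2·OEt2 (2 equiv), CH2Cl2, -78 °C; aq. NH4Cl
Reagents that add atoms: (2-bromoallyloxy)triethylsilane 22, C=C(Br)CO[Si](CC)(CC)CC
Why: Cram-chelate-controlled Grignard addition: magnesium bridges the C9 carbonyl oxygen and the MOM-bearing O8, the vinyl group attacks the aldehyde face on the side of H8 and away from C7, and this should set C9 with O8 and O9 syn, while the ester is inert at -78 °C.

Step 14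
Reactants: 25 allylic alcohol
Product: 26 C10-C14 epoxy alcohol (O10 syn to O9 along C8-C9-C10-C1)
Conditions: VO(acac)2 (5 mol %), t-BuOOH (decane), CH2Cl2, 0 °C
Reagents that add atoms: tert-butyl hydroperoxide, CC(C)(C)OO
Why: Hydroxyl-directed vanadium-catalysed epoxidation touches only the allylic alcohol alkene, and the vanadate of O9 delivers oxygen to the face that keeps C8 away from the geminal CH2OTES group (A1,2 strain), which should set C10 with O10 syn to O9 along the C8-C9-C10-C1 chain.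

Step 15
Reactants: 26 epoxy alcohol
Product: 28 triol (C15 primary allylic OH, C9 secondary OH, C10 tertiary OH with the C14 methyl), via epoxy diol 27 (not isolated)
Conditions: i-Bu2AlH (4 equiv), CH2Cl2, -78 °C; then LiEt3BH (5 equiv), THF, -78 to 0 °C; aq. potassium sodium tartrate
Reagents that add atoms: none
Why: i-Bu2AlH reduces the conjugated ester in the 1,2-sense to the C15 allylic alcohol and LiEt3BH then opens the epoxide by SN2 attack at the unsubstituted carbon C14, which makes the C14 methyl group and leaves the C10-O bond and its configuration untouched.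

Step 16
Reactants: 28 triol; 2 tert-butyl(chloro)diphenylsilane
Product: 29 O15-TBDPS ether (9,10-diol)
Conditions: 2 (1.1 equiv), imidazole, CH2Cl2, 0 °C
Reagents that add atoms: tert-butyl(chloro)diphenylsilane 2, CC(C)(C)[Si](Cl)(c1ccccc1)c1ccccc1
Why: Steric discrimination in silylation: the bulky chlorosilane reacts only at the primary allylic O15-H and leaves the hindered secondary and tertiary hydroxyls free.

Step 17
Reactants: 29 9,10-diol; 30 3-methylbutanoic anhydride
Product: 31 O9 isovalerate (O10-H free)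
Conditions: 30, DMAP (0.2 equiv), Et3N, CH2Cl2, rt
Reagents that add atoms: 3-methylbutanoic anhydride 30, CC(C)CC(=O)OC(=O)CC(C)C
Why: DMAP-catalysed acyl transfer acylates the secondary O9-H, whereas the tertiary O10-H is too hindered to react.

Step 18
Reactants: 31 isovalerate
Product: 32 C2 iodoalkyne
Conditions: NIS, AgNO3 (0.2 equiv), DMF, rt, dark
Reagents that add atoms: N-iodosuccinimide, O=C1CCC(=O)N1I
Why: Silver-catalysed iododesilylation of the alkynylsilane with NIS should give the 1-iodoalkyne needed for chromium insertion faster than NIS attacks the inductively deactivated C11=C13 alkene.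

Step 19
Reactants: 32 iodoalkyne
Product: 33 1,10-diol (C1 primary OH, C10 tertiary OH)
Conditions: PPTS (cat.), MeOH/CH2Cl2, 0 °C
Reagents that add atoms: none
Why: Acid-catalysed methanolysis removes the TES ether, the most labile silyl group present, and leaves the TBS, TBDPS, MOM and PMB ethers in place.

Step 20
Reactants: 33 1,10-diol
Product: 34 C1 aldehyde with free O10-H
Conditions: IBX, DMSO, rt
Reagents that add atoms: none
Why: IBX oxidises the primary alcohol of the 1,2-diol without glycol cleavage and the tertiary O10-H cannot be oxidised, so that a non-enolisable α-hydroxy aldehyde should result.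

Step 21
Reactants: 34 iodoalkyne aldehyde
Product: 35 ten-membered cyclic enyne carbinol (C1-C2 bond formed, C1 epimers)
Conditions: CrCl2 (10 equiv), NiCl2 (1 mol %), THF, rt, slow addition to 1 mM
Reagents that add atoms: none
Why: Intramolecular Nozaki-Hiyama-Kishi alkynylation: divalent chromium inserts into the C2-I bond and the chemoselective alkynylchromium species adds to the C1 aldehyde, a closure known for strained ten-membered cyclic enynes and helped here by the Z C4=C5 alkene and the fully substituted C6-C10 chain, while the new C1 carbinol centre is removed in step 22.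

Step 22
Reactants: 35 macrocyclic carbinol
Product: 37 bicyclic 3(2H)-furanone (O10-C3 bond, C1 ketone, C2=C3), via hydroxy ynone 36 (not isolated)
Conditions: DMP, CH2Cl2, 0 °C to rt; aqueous wash; then AuCl(PPh3)/AgOTf (5 mol %), toluene, rt
Reagents that add atoms: none
Why: Dess-Martin oxidation gives the strained α'-hydroxy ynone and cationic gold then activates the alkyne for 5-endo-dig attack of O10-H on C3 (cycloisomerisation to a 3(2H)-furanone), which releases the alkyne strain and does not touch C10.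

Step 23
Reactants: 37 furanone
Product: 39 C8 alcohol, via bipyridinium salt 38 (not isolated)
Conditions: Me3SiOTf, 2,2'-bipyridyl, CH2Cl2, 0 °C to rt; then H2O
Reagents that add atoms: none
Why: The silyl triflate/bipyridyl pair converts the MOM acetal into an N-(alkoxymethyl)bipyridinium salt that water hydrolyses to the alcohol under almost neutral conditions, so that the silyl ethers, the PMB ether and the ester should survive.

Step 24
Reactants: 39 C8 alcohol; 40 methacrylic anhydride
Product: 41 O8 methacrylate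
Conditions: 40, DMAP (0.2 equiv), Et3N, CH2Cl2, rt
Reagents that add atoms: methacrylic anhydride 40, C=C(C)C(=O)OC(=O)C(C)=C
Why: DMAP-catalysed acylation of the only free hydroxyl installs the methacrylate before O6 and C12 are unmasked, so that O8 cannot compete for C12 later.

Step 25
Reactants: 41 methacrylate
Product: 42 C12 allylic alcohol
Conditions: DDQ, CH2Cl2/pH 7 buffer, 0 °C
Reagents that add atoms: none
Why: Oxidative cleavage of the PMB ether by DDQ (hydride abstraction and hydrolysis of the oxocarbenium ion) is selective for the electron-rich benzyl ether over the electron-poor dienone and the acrylate.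

Step 26
Reactants: 42 C12 allylic alcohol
Product: 44 C12 acrylic acid (O6-TBS and O15-TBDPS retained), via enal 43 (not isolated)
Conditions: TEMPO (cat.), PhI(OAc)2, CH2Cl2, rt; then t-BuOH/H2O, 2-methylbut-2-ene, NaH2PO4, NaClO2, 0 °C to rt
Reagents that add atoms: sodium chlorite, [Na+].[O-]Cl=O
Why: Oxoammonium oxidation (TEMPO/PhI(OAc)2) of the only free alcohol gives the enal and Pinnick oxidation in the same flask takes it to the acrylic acid, with 2-methylbut-2-ene trapping hypochlorous acid before it reaches the alkenes.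

Step 27
Reactants: 44 C12 acid
Product: 46 CNP0552093.1 (target), via seco acid 45 (not isolated)
Conditions: HF·pyridine, THF, 0 °C to rt
Reagents that add atoms: none
Why: Fluoride-driven cleavage of both silyl ethers frees O15-H and O6-H, and the γ-hydroxy acid should lactonise in the acidic medium (5-exo-trig acyl substitution) to the trans-fused α-methylene-γ-lactone with retention at C6, because only the acyl C-O bond is exchanged.

**Compound list**
1 | (S)-5-(hydroxymethyl)furan-2(5H)-one | O=C1C=C[C@@H](CO)O1 | starting material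
2 | tert-butyl(chloro)diphenylsilane | CC(C)(C)[Si](Cl)(c1ccccc1)c1ccccc1 | starting material
3 | (S)-5-[(tert-butyldiphenylsilyloxy)methyl]furan-2(5H)-one | O=C1C=C[C@@H](CO[Si](c2ccccc2)(c2ccccc2)C(C)(C)C)O1 | intermediate
4 | 2-bromoprop-2-en-1-ol | C=C(Br)CO | starting material
5 | 4-methoxybenzyl chloride | COc1ccc(CCl)cc1 | starting material
6 | 2-bromo-3-(4-methoxybenzyloxy)prop-1-ene | C=C(Br)COCc1ccc(OC)cc1 | intermediate
7 | 2-(phenylsulfonyl)-3-phenyloxaziridine (racemic) | O=S(=O)(c1ccccc1)N1OC1c1ccccc1 | starting material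
8 | [3-(4-methoxybenzyloxy)prop-1-en-2-yl]lithium | [Li]C(=C)COCc1ccc(OC)cc1 | intermediate
9 | lithium bis[3-(4-methoxybenzyloxy)prop-1-en-2-yl]cuprate | [Li+].C=C(COCc1ccc(OC)cc1)[Cu-]C(=C)COCc1ccc(OC)cc1 | intermediate
10 | lithium enolate of the C7 adduct | [Li]OC1=C[C@H](C(=C)COCc2ccc(OC)cc2)[C@@H](CO[Si](c2ccccc2)(c2ccccc2)C(C)(C)C)O1 | intermediate
11 | (3S,4S,5S) all-trans hydroxy lactone (C6 OH, C7 branch, C8) | O=C1[C@@H](O)[C@H](C(=C)COCc2ccc(OC)cc2)[C@@H](CO[Si](c2ccccc2)(c2ccccc2)C(C)(C)C)O1 | intermediate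
12 | O6-TBS lactone | O=C1[C@@H](O[Si](C)(C)C(C)(C)C)[C@H](C(=C)COCc2ccc(OC)cc2)[C@@H](CO[Si](c2ccccc2)(c2ccccc2)C(C)(C)C)O1 | intermediate
13 | lactol (C5 epimers) | OC1[C@@H](O[Si](C)(C)C(C)(C)C)[C@H](C(=C)COCc2ccc(OC)cc2)[C@@H](CO[Si](c2ccccc2)(c2ccccc2)C(C)(C)C)O1 | intermediate
14 | ethyl (triphenylphosphoranylidene)acetate | CCOC(=O)C=P(c1ccccc1)(c1ccccc1)c1ccccc1 | starting material
15 | ethyl bromo(triphenylphosphoranylidene)acetate | CCOC(=O)C(Br)=P(c1ccccc1)(c1ccccc1)c1ccccc1 | intermediate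
16 | (Z)-bromoenoate with free O8-H | CCOC(=O)/C(Br)=C/[C@@H](O[Si](C)(C)C(C)(C)C)[C@H](C(=C)COCc1ccc(OC)cc1)[C@H](O)CO[Si](c1ccccc1)(c1ccccc1)C(C)(C)C | intermediate
17 | O8-MOM bromoenoate | CCOC(=O)/C(Br)=C/[C@@H](O[Si](C)(C)C(C)(C)C)[C@H](C(=C)COCc1ccc(OC)cc1)[C@H](OCOC)CO[Si](c1ccccc1)(c1ccccc1)C(C)(C)C | intermediate
18 | C9 primary alcohol | CCOC(=O)/C(Br)=C/[C@@H](O[Si](C)(C)C(C)(C)C)[C@H](C(=C)COCc1ccc(OC)cc1)[C@H](OCOC)CO | intermediate
19 | ethynyltrimethylsilane | C#C[Si](C)(C)C | starting material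
20 | TMS-enynoate alcohol | CCOC(=O)/C(C#C[Si](C)(C)C)=C/[C@@H](O[Si](C)(C)C(C)(C)C)[C@H](C(=C)COCc1ccc(OC)cc1)[C@H](OCOC)CO | intermediate
21 | C9 aldehyde | CCOC(=O)/C(C#C[Si](C)(C)C)=C/[C@@H](O[Si](C)(C)C(C)(C)C)[C@H](C(=C)COCc1ccc(OC)cc1)[C@H](OCOC)C=O | intermediate
22 | (2-bromoallyloxy)triethylsilane | C=C(Br)CO[Si](CC)(CC)CC | intermediate
23 | [3-(triethylsilyloxy)prop-1-en-2-yl]lithium | [Li]C(=C)CO[Si](CC)(CC)CC | intermediate
24 | [3-(triethylsilyloxy)prop-1-en-2-yl]magnesium bromide | Br[Mg]C(=C)CO[Si](CC)(CC)CC | intermediate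
25 | C9 allylic alcohol | CCOC(=O)/C(C#C[Si](C)(C)C)=C/[C@@H](O[Si](C)(C)C(C)(C)C)[C@H](C(=C)COCc1ccc(OC)cc1)[C@H](OCOC)[C@@H](O)C(=C)CO[Si](CC)(CC)CC | intermediate
26 | C10-C14 epoxy alcohol | CCOC(=O)/C(C#C[Si](C)(C)C)=C/[C@@H](O[Si](C)(C)C(C)(C)C)[C@H](C(=C)COCc1ccc(OC)cc1)[C@H](OCOC)[C@@H](O)[C@@]1(CO1)CO[Si](CC)(CC)CC | intermediate
27 | epoxy diol | OC/C(C#C[Si](C)(C)C)=C/[C@@H](O[Si](C)(C)C(C)(C)C)[C@H](C(=C)COCc1ccc(OC)cc1)[C@H](OCOC)[C@@H](O)[C@@]1(CO1)CO[Si](CC)(CC)CC | intermediate
28 | 9,10,15-triol | OC/C(C#C[Si](C)(C)C)=C/[C@@H](O[Si](C)(C)C(C)(C)C)[C@H](C(=C)COCc1ccc(OC)cc1)[C@H](OCOC)[C@@H](O)[C@](C)(O)CO[Si](CC)(CC)CC | intermediate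
29 | O15-TBDPS 9,10-diol | CC(C)(C)[Si](c1ccccc1)(c1ccccc1)OC/C(C#C[Si](C)(C)C)=C/[C@@H](O[Si](C)(C)C(C)(C)C)[C@H](C(=C)COCc1ccc(OC)cc1)[C@H](OCOC)[C@@H](O)[C@](C)(O)CO[Si](CC)(CC)CC | intermediate
30 | 3-methylbutanoic anhydride | CC(C)CC(=O)OC(=O)CC(C)C | starting material
31 | O9 isovalerate | CC(C)(C)[Si](c1ccccc1)(c1ccccc1)OC/C(C#C[Si](C)(C)C)=C/[C@@H](O[Si](C)(C)C(C)(C)C)[C@H](C(=C)COCc1ccc(OC)cc1)[C@H](OCOC)[C@@H](OC(=O)CC(C)C)[C@](C)(O)CO[Si](CC)(CC)CC | intermediate
32 | C2 iodoalkyne | CC(C)(C)[Si](c1ccccc1)(c1ccccc1)OC/C(C#CI)=C/[C@@H](O[Si](C)(C)C(C)(C)C)[C@H](C(=C)COCc1ccc(OC)cc1)[C@H](OCOC)[C@@H](OC(=O)CC(C)C)[C@](C)(O)CO[Si](CC)(CC)CC | intermediate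
33 | 1,10-diol | CC(C)(C)[Si](c1ccccc1)(c1ccccc1)OC/C(C#CI)=C/[C@@H](O[Si](C)(C)C(C)(C)C)[C@H](C(=C)COCc1ccc(OC)cc1)[C@H](OCOC)[C@@H](OC(=O)CC(C)C)[C@](C)(O)CO | intermediate
34 | C1 aldehyde | CC(C)(C)[Si](c1ccccc1)(c1ccccc1)OC/C(C#CI)=C/[C@@H](O[Si](C)(C)C(C)(C)C)[C@H](C(=C)COCc1ccc(OC)cc1)[C@H](OCOC)[C@@H](OC(=O)CC(C)C)[C@](C)(O)C=O | intermediate
35 | ten-membered enyne carbinol (C1 epimers) | CC(C)(C)[Si](c1ccccc1)(c1ccccc1)OC/C1=C/[C@@H](O[Si](C)(C)C(C)(C)C)[C@H](C(=C)COCc2ccc(OC)cc2)[C@H](OCOC)[C@@H](OC(=O)CC(C)C)[C@](C)(O)C(O)C#C1 | intermediate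
36 | macrocyclic α'-hydroxy ynone | CC(C)(C)[Si](c1ccccc1)(c1ccccc1)OC/C1=C/[C@@H](O[Si](C)(C)C(C)(C)C)[C@H](C(=C)COCc2ccc(OC)cc2)[C@H](OCOC)[C@@H](OC(=O)CC(C)C)[C@](C)(O)C(=O)C#C1 | intermediate
37 | bicyclic furanone (O8-MOM) | CC(C)(C)[Si](c1ccccc1)(c1ccccc1)OC/C1=C/[C@@H](O[Si](C)(C)C(C)(C)C)[C@H](C(=C)COCc2ccc(OC)cc2)[C@H](OCOC)[C@@H](OC(=O)CC(C)C)[C@]2(C)OC1=CC2=O | intermediate
38 | N-(O8-methyl)-2,2'-bipyridinium triflate | CC(C)(C)[Si](c1ccccc1)(c1ccccc1)OC/C1=C/[C@@H](O[Si](C)(C)C(C)(C)C)[C@H](C(=C)COCc2ccc(OC)cc2)[C@H](OC[n+]3ccccc3-c3ccccn3)[C@@H](OC(=O)CC(C)C)[C@]2(C)OC1=CC2=O.[O-]S(=O)(=O)C(F)(F)F | intermediate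
39 | C8 alcohol | CC(C)(C)[Si](c1ccccc1)(c1ccccc1)OC/C1=C/[C@@H](O[Si](C)(C)C(C)(C)C)[C@H](C(=C)COCc2ccc(OC)cc2)[C@H](O)[C@@H](OC(=O)CC(C)C)[C@]2(C)OC1=CC2=O | intermediate
40 | methacrylic anhydride | C=C(C)C(=O)OC(=O)C(C)=C | starting material
41 | O8 methacrylate | CC(C)(C)[Si](c1ccccc1)(c1ccccc1)OC/C1=C/[C@@H](O[Si](C)(C)C(C)(C)C)[C@H](C(=C)COCc2ccc(OC)cc2)[C@H](OC(=O)C(C)=C)[C@@H](OC(=O)CC(C)C)[C@]2(C)OC1=CC2=O | intermediate
42 | C12 allylic alcohol | CC(C)(C)[Si](c1ccccc1)(c1ccccc1)OC/C1=C/[C@@H](O[Si](C)(C)C(C)(C)C)[C@H](C(=C)CO)[C@H](OC(=O)C(C)=C)[C@@H](OC(=O)CC(C)C)[C@]2(C)OC1=CC2=O | intermediate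
43 | C12 enal | CC(C)(C)[Si](c1ccccc1)(c1ccccc1)OC/C1=C/[C@@H](O[Si](C)(C)C(C)(C)C)[C@H](C(=C)C=O)[C@H](OC(=O)C(C)=C)[C@@H](OC(=O)CC(C)C)[C@]2(C)OC1=CC2=O | intermediate
44 | C12 acrylic acid | CC(C)(C)[Si](c1ccccc1)(c1ccccc1)OC/C1=C/[C@@H](O[Si](C)(C)C(C)(C)C)[C@H](C(=C)C(=O)O)[C@H](OC(=O)C(C)=C)[C@@H](OC(=O)CC(C)C)[C@]2(C)OC1=CC2=O | intermediate
45 | seco hydroxy acid (O6-H, O15-H free) | OC/C1=C/[C@@H](O)[C@H](C(=C)C(=O)O)[C@H](OC(=O)C(C)=C)[C@@H](OC(=O)CC(C)C)[C@]2(C)OC1=CC2=O | intermediate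
46 | CNP0552093.1 | C=C(C)C(=O)O[C@H]1[C@H]2C(=C)C(=O)O[C@@H]2/C=C(/CO)C2=CC(=O)[C@@](C)(O2)[C@@H]1OC(=O)CC(C)C | target

**Step count**
- Total steps: 27.
- Longest linear sequence: 24 steps (from 1 through steps 1, 3-5, 7-11 and 13-27).

**Steps most likely to fail**

Risk 1 (step 21).
- What may go wrong: intermolecular coupling and protodemetalation of the alkynylchromium species may outrun closure, because the linear C1-C2-C3-C4 segment strains the ten-membered transition state.
- Fallback: it sets out from 31 and comes back at 37, and it replaces the sp carbon C2 by an sp2 carbon so that a less strained diene ring is closed.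
- K2CO3 in MeOH at 0 °C removes the C-silyl group to give the terminal enyne F1.
- Hydrozirconation with Cp2Zr(H)Cl followed by iodine gives the (E)-dienyl iodide F2.
- PPTS in MeOH gives the 1,10-diol F3, and IBX gives the hydroxy aldehyde F4.
- An alkenyl Nozaki-Hiyama-Kishi closure (CrCl2, NiCl2 cat., DMSO/THF, high dilution) gives the cyclodecadienol F5, and DMP gives the α'-hydroxy dienone F6.
- A Wacker-type oxidative cyclisation (PdCl2(MeCN)2, CuCl, O2, DME) joins O10 to C3 and restores C2=C3, which gives 37.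

Risk 2 (step 3).
- What may go wrong: the oxidant may be consumed by organocopper residues, and the enolate may be lost to proton transfer or to addition onto the sulfonimine, so that hydroxylation in the copper-containing mixture stays incomplete.
- Fallback: it sets out from 3 and 6 and comes back at 11, and it separates the two bond formations.
- The cuprate addition (through 8, 9 and 10) is quenched with aq. NH4Cl, and the trans-4,5-disubstituted lactone F7 is isolated.
- A copper-free potassium enolate is then made with KN(SiMe3)2 in THF at -78 °C and hydroxylated with 7 anti to the C7 branch, which gives 11.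

Risk 3 (step 7).
- What may go wrong: slow ring opening of the hindered lactol may force long heating, during which the freed O8-H can add to C5 of the bromoenoate (oxa-Michael ring closure) or C6 can epimerise.
- Fallback: it sets out from 12 and comes back at 17, and it avoids the lactol altogether.
- Aminolysis of 12 with MeNH(OMe)·HCl and Me3Al opens the scaffold to the hydroxy Weinreb amide F8.
- Immediate treatment with MOMCl and i-Pr2NEt gives the O8-MOM amide F9.
- i-Bu2AlH at -78 °C gives the acyclic C5 aldehyde F10.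
- F10 has no free hydroxyl and should react with 15 in CH2Cl2 at rt to give 17 directly.

**Further compounds**
F1 | step 21 | terminal enyne (C2-H) | CC(C)(C)[Si](c1ccccc1)(c1ccccc1)OC/C(C#C)=C/[C@@H](O[Si](C)(C)C(C)(C)C)[C@H](C(=C)COCc1ccc(OC)cc1)[C@H](OCOC)[C@@H](OC(=O)CC(C)C)[C@](C)(O)CO[Si](CC)(CC)CC
F2 | step 21 | (E)-dienyl iodide | CC(C)(C)[Si](c1ccccc1)(c1ccccc1)OC/C(/C=C/I)=C/[C@@H](O[Si](C)(C)C(C)(C)C)[C@H](C(=C)COCc1ccc(OC)cc1)[C@H](OCOC)[C@@H](OC(=O)CC(C)C)[C@](C)(O)CO[Si](CC)(CC)CC
F3 | step 21 | dienyl iodide 1,10-diol | CC(C)(C)[Si](c1ccccc1)(c1ccccc1)OC/C(/C=C/I)=C/[C@@H](O[Si](C)(C)C(C)(C)C)[C@H](C(=C)COCc1ccc(OC)cc1)[C@H](OCOC)[C@@H](OC(=O)CC(C)C)[C@](C)(O)CO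
F4 | step 21 | dienyl iodide hydroxy aldehyde | CC(C)(C)[Si](c1ccccc1)(c1ccccc1)OC/C(/C=C/I)=C/[C@@H](O[Si](C)(C)C(C)(C)C)[C@H](C(=C)COCc1ccc(OC)cc1)[C@H](OCOC)[C@@H](OC(=O)CC(C)C)[C@](C)(O)C=O
F5 | step 21 | (2E,4E)-cyclodecadienol (C1 epimers) | OC1/C=C/C(CO[Si](c2ccccc2)(c2ccccc2)C(C)(C)C)=C\[C@@H](O[Si](C)(C)C(C)(C)C)[C@H](C(=C)COCc2ccc(OC)cc2)[C@H](OCOC)[C@@H](OC(=O)CC(C)C)[C@]1(C)O
F6 | step 21 | α'-hydroxy cyclodecadienone | O=C1/C=C/C(CO[Si](c2ccccc2)(c2ccccc2)C(C)(C)C)=C\[C@@H](O[Si](C)(C)C(C)(C)C)[C@H](C(=C)COCc2ccc(OC)cc2)[C@H](OCOC)[C@@H](OC(=O)CC(C)C)[C@]1(C)O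
F7 | step 3 | trans-4,5-disubstituted lactone without O6 | O=C1C[C@H](C(=C)COCc2ccc(OC)cc2)[C@@H](CO[Si](c2ccccc2)(c2ccccc2)C(C)(C)C)O1
F8 | step 7 | hydroxy Weinreb amide | CON(C)C(=O)[C@@H](O[Si](C)(C)C(C)(C)C)[C@H](C(=C)COCc1ccc(OC)cc1)[C@H](O)CO[Si](c1ccccc1)(c1ccccc1)C(C)(C)C
F9 | step 7 | O8-MOM Weinreb amide | CON(C)C(=O)[C@@H](O[Si](C)(C)C(C)(C)C)[C@H](C(=C)COCc1ccc(OC)cc1)[C@H](OCOC)CO[Si](c1ccccc1)(c1ccccc1)C(C)(C)C
F10 | step 7 | acyclic C5 aldehyde | O=C[C@@H](O[Si](C)(C)C(C)(C)C)[C@H](C(=C)COCc1ccc(OC)cc1)[C@H](OCOC)CO[Si](c1ccccc1)(c1ccccc1)C(C)(C)C
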